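**Strategy.** The route rests on cutting the C3–C4 bond of the 1,2-dioxane. C3, the peroxyhemiketal carbon held between O2 and OH, is a masked acetyl carbonyl tied to C6 through O1–O2. In the key step the enolate of a γ-peracetoxy α-methyl aldehyde adds to its own perester carbonyl; the tetrahedral intermediate is the six-membered ring O1–O2–C3–C4–C5–C6, and the activating formyl group then leaves as formate. The precursor is an open-chain tertiary peracetate aldehyde. The side-chain stereocentre is bought with (R)-citronellal, C6 is set by catalytic asymmetric hydroperoxidation of an enone, and C3 and C4 settle under thermodynamic control.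

Key step: step 11

Assumption (chemistry): in step 8 the quinidine-derived primary amine salt is taken to deliver the (5S)-dioxolanol; if the sense proves opposite, the pseudoenantiomeric 9-amino-9-deoxy-epi-quinine salt is used and nothing else changes.

Step 1
Reactants: 1 (R)-citronellal
Product: 2 (4R)-4,8-dimethylnon-7-en-1-yne
Conditions: dimethyl (1-diazo-2-oxopropyl)phosphonate, K2CO3, MeOH, 0 → 20 °C
Reagents that add atoms: dimethyl (1-diazo-2-oxopropyl)phosphonate, COP(=O)(OC)C(=[N+]=[N-])C(C)=O
Why: Seyferth–Gilbert homologation (Ohira–Bestmann variant) turns the aldehyde into the terminal alkyne under mild base, and the stereocentre, β to the carbonyl, is not touched.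

Step 2
Reactants: 2 (4R)-4,8-dimethylnon-7-en-1-yne
Product: 4 (4R)-4-methylhept-6-yn-1-ol, via (4R)-4-methylhept-6-ynal 3 (not isolated)
Conditions: O3, CH2Cl2–MeOH, −78 °C, stopped at first excess of ozone; then NaBH4, −78 → 0 °C
Reagents that add atoms: ozone, [O-][O+]=O
Why: Ozonolysis with reductive work-up should cleave only the electron-rich trisubstituted alkene, which reacts with ozone far faster than the terminal alkyne, and NaBH4 reduces the aldehyde in the same flask.

Step 3
Reactants: 4 (4R)-4-methylhept-6-yn-1-ol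
Product: 5 (4R)-4-methylhept-6-yn-1-yl 4-methylbenzenesulfonate
Conditions: TsCl, Et3N, DMAP (cat.), CH2Cl2, 0 → 20 °C
Reagents that add atoms: 4-methylbenzenesulfonyl chloride, Cc1ccc(cc1)S(Cl)(=O)=O
Why: Standard sulfonylation of a primary alcohol gives the leaving group for the chain-extending coupling.

Step 4
Reactants: 6 (5-chloropent-1-yn-1-yl)benzene
Product: 7 [(1Z)-5-chloropent-1-en-1-yl]benzene
Conditions: H2 (1 atm), Pd/CaCO3 poisoned with Pb(OAc)2, quinoline, hexane–EtOAc, 20 °C
Reagents that add atoms: none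
Why: Lindlar semihydrogenation adds H2 syn to the aryl alkyne and so fixes the Z-styrene on a small fragment before any peroxide is present; the alkyl chloride is inert.

Step 5
Reactants: 5 (4R)-4-methylhept-6-yn-1-yl 4-methylbenzenesulfonate; 7 [(1Z)-5-chloropent-1-en-1-yl]benzene
Product: 9 [(1Z,9R)-9-methyldodec-1-en-11-yn-1-yl]benzene, via [(4Z)-5-phenylpent-4-en-1-yl]magnesium chloride 8 (not isolated)
Conditions: 7, Mg, BrCH2CH2Br (cat.), THF, 50 °C; separately 5, EtMgBr (1.05 equiv), THF, 0 °C; then 8 (1.4 equiv), Li2CuCl4 (3 mol %), −78 → 20 °C; aq. NH4Cl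
Reagents that add atoms: none
Why: Copper-catalysed coupling of a primary alkyl Grignard reagent with a primary tosylate joins the two three-carbon arms into the six-methylene tether, the acidic alkyne C–H being parked as its magnesium acetylide and the Z-alkene being untouched.

Step 6
Reactants: 9 [(1Z,9R)-9-methyldodec-1-en-11-yn-1-yl]benzene
Product: 11 (3E,6R,13Z)-4,6-dimethyl-14-phenyltetradeca-3,13-dien-2-ol (2RS), via E-alkenyldimethylalane 10 (not isolated)
Conditions: AlMe3 (2 equiv), (C5H5)2ZrCl2 (0.2 equiv), CH2Cl2, 0 → 20 °C; then n-BuLi, hexane–THF, −78 °C; MeCHO, −78 → 0 °C; aq. KNaC4H4O6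
Reagents that add atoms: trimethylaluminium, C[Al](C)C; acetaldehyde, CC=O
Why: Negishi zirconium-catalysed methylalumination adds Me and Al syn across the terminal alkyne with methyl on the internal carbon, which fixes the E-trisubstituted alkene, and the derived alanate adds to acetaldehyde; the new carbinol centre forms without control and is erased in step 7.

Step 7
Reactants: 11 (3E,6R,13Z)-4,6-dimethyl-14-phenyltetradeca-3,13-dien-2-ol
Product: 12 (3E,6R,13Z)-4,6-dimethyl-14-phenyltetradeca-3,13-dien-2-one
Conditions: MnO2 (activated, excess), CH2Cl2, 20 °C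
Reagents that add atoms: none
Why: Allylic oxidation with MnO2 should give the E-enone without touching the isolated Z-styrene.

Step 8
Reactants: 12 (3E,6R,13Z)-4,6-dimethyl-14-phenyltetradeca-3,13-dien-2-one
Product: 13 (5S)-3,5-dimethyl-5-[(2R,9Z)-2-methyl-10-phenyldec-9-en-1-yl]-1,2-dioxolan-3-ol (3RS)
Conditions: 9-amino-9-deoxy-epi-quinidine (10 mol %), CCl3CO2H (20 mol %), 50 % aq. H2O2 (3 equiv), 1,4-dioxane, 30 °C
Reagents that add atoms: hydrogen peroxide, OO
Why: Amine-catalysed asymmetric conjugate hydroperoxidation (the first half of a Weitz–Scheffer epoxidation, stopped at the peroxide under acidic conditions) adds HOO to one face of the E-configured iminium ion, so the catalyst sets the quaternary C–OO centre, and the β-hydroperoxy ketone is trapped as the cyclic peroxyhemiketal; this enone is a hindered β,β-disubstituted member of the known substrate class.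

Step 9
Reactants: 13 (5S)-3,5-dimethyl-5-[(2R,9Z)-2-methyl-10-phenyldec-9-en-1-yl]-1,2-dioxolan-3-ol
Product: 15 (4S,6R,13Z)-1-methoxy-2,4,6-trimethyl-14-phenyltetradeca-1,13-dien-4-yl ethaneperoxoate, via enol ether hydroperoxide 14 (not isolated)
Conditions: 13, KN(SiMe3)2 (1.05 equiv), THF, −78 °C; added to Ph3P=CHOMe [2.5 equiv, from Ph3P(CH2OMe)Cl and KN(SiMe3)2], −78 → 0 °C; then Ac2O (6 equiv), −78 → 0 °C; aq. NaHCO3
Reagents that add atoms: (methoxymethyl)triphenylphosphonium chloride, [Cl-].COC[P+](c1ccccc1)(c1ccccc1)c1ccccc1; acetic anhydride, CC(=O)OC(C)=O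
Why: Wittig methoxymethylenation of the ring-opened ketone adds the future formyl carbon while the peroxide is kept as its potassium salt (no leaving group for epoxide closure), and the peroxide anion is then O-acetylated in the same flask to the tertiary perester; no stereocentre is affected and the enol ether geometry is irrelevant.

Step 10
Reactants: 15 (4S,6R,13Z)-1-methoxy-2,4,6-trimethyl-14-phenyltetradeca-1,13-dien-4-yl ethaneperoxoate
Product: 16 (4S,6R,13Z)-2,4,6-trimethyl-1-oxo-14-phenyltetradec-13-en-4-yl ethaneperoxoate (2RS)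
Conditions: 1 M aq. HCl–THF (1:5), 0 → 20 °C
Reagents that add atoms: water, O
Why: Mild acid hydrolysis of the methyl enol ether should release the α-methyl aldehyde without harming the tertiary peracetate or the Z-styrene; the α-centre forms as a mixture and is enolised in the next step.

Step 11
Reactants: 16 (4S,6R,13Z)-2,4,6-trimethyl-1-oxo-14-phenyltetradec-13-en-4-yl ethaneperoxoate
Product: 18 (3S,4R,6S)-3,4,6-trimethyl-6-[(2R,9Z)-2-methyl-10-phenyldec-9-en-1-yl]-1,2-dioxan-3-ol (CNP0140061.2), via 4-formyl peroxyhemiketal 17 (not isolated)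
Conditions: LiN(SiMe3)2 (1.1 equiv), THF (0.01 M), 16 added slowly, −78 → −40 °C; then K2CO3, MeOH–H2O, 0 → 20 °C; pH 7 buffer; chromatography; the (4S) epimer is re-equilibrated (DBU cat., CH2Cl2) and recycled
Reagents that add atoms: none
Why: Proposed new method: LiN(SiMe3)2 removes the formyl α-hydrogen of 16 (far more acidic than the peracetate CH3) and the enolate carbon C4 adds to the tethered perester carbonyl C3, so that the tetrahedral alkoxide, which would collapse in an ordinary Claisen condensation, is here the lithium salt of peroxyhemiketal 17; aqueous K2CO3/MeOH then removes the formyl group of this non-enolisable α-formyl ketone by retro-Claisen cleavage (attack of hydroxide or of the internal peroxide anion on CHO), giving formate and 18. The closest known reaction types are the Dieckmann/Claisen acylation of enolates by activated esters and the base deformylation of α-formyl ketones; acyl transfer from a perester oxygen to carbon has not been described. The 1,2-dioxane closes in the 6-exo-trig mode through a chair-like transition state. C3 is set thermodynamically by the anomeric effect (axial OH, reversible hemiketal), and C4 is set by protonation and base equilibration of the ketone enolate relative to the catalyst-derived C6: the (4R) epimer can hold 3-Me, 4-Me and the C6 chain equatorial with only the C6 methyl axial, whereas the (4S) epimer must place the branched chain axial, so only a modest preference for 18 is expected and the minor epimer is separated and recycled. The step needs attack at the perester carbonyl and not at the peroxide oxygen, the mode known for intermolecular carbanion–perester reactions; the tether allows O-attack only as a strained 4-exo-tet closure to an oxetane, whereas carbonyl attack is a strain-free six-membered closure helped by lithium coordination, and high dilution suppresses intermolecular aldol and O-acylation.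

**Compound list**

1 | (R)-citronellal, (3R)-3,7-dimethyloct-6-enal | C[C@H](CCC=C(C)C)CC=O | starting material
2 | (4R)-4,8-dimethylnon-7-en-1-yne | C[C@H](CCC=C(C)C)CC#C | intermediate
3 | (4R)-4-methylhept-6-ynal | C[C@H](CCC=O)CC#C | intermediate (not isolated)
4 | (4R)-4-methylhept-6-yn-1-ol | C[C@H](CCCO)CC#C | intermediate
5 | (4R)-4-methylhept-6-yn-1-yl 4-methylbenzenesulfonate | C[C@H](CCCOS(=O)(=O)c1ccc(C)cc1)CC#C | intermediate
6 | (5-chloropent-1-yn-1-yl)benzene | ClCCCC#Cc1ccccc1 | starting material
7 | [(1Z)-5-chloropent-1-en-1-yl]benzene | ClCCC/C=C\c1ccccc1 | intermediate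
8 | [(4Z)-5-phenylpent-4-en-1-yl]magnesium chloride | Cl[Mg]CCC/C=C\c1ccccc1 | intermediate (not isolated)
9 | [(1Z,9R)-9-methyldodec-1-en-11-yn-1-yl]benzene | C[C@H](CCCCCC/C=C\c1ccccc1)CC#C | intermediate
10 | dimethyl[(1E,4R,11Z)-2,4-dimethyl-12-phenyldodeca-1,11-dien-1-yl]alumane | C[Al](C)/C=C(\C)C[C@H](C)CCCCCC/C=C\c1ccccc1 | intermediate (not isolated)
11 | (3E,6R,13Z)-4,6-dimethyl-14-phenyltetradeca-3,13-dien-2-ol (2RS) | CC(O)/C=C(\C)C[C@H](C)CCCCCC/C=C\c1ccccc1 | intermediate
12 | (3E,6R,13Z)-4,6-dimethyl-14-phenyltetradeca-3,13-dien-2-one | CC(=O)/C=C(\C)C[C@H](C)CCCCCC/C=C\c1ccccc1 | intermediate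
13 | (5S)-3,5-dimethyl-5-[(2R,9Z)-2-methyl-10-phenyldec-9-en-1-yl]-1,2-dioxolan-3-ol (3RS) | C[C@H](CCCCCC/C=C\c1ccccc1)C[C@@]1(C)CC(C)(O)OO1 | intermediate
14 | (4S,6R,13Z)-1-methoxy-2,4,6-trimethyl-14-phenyltetradeca-1,13-dien-4-yl hydroperoxide (formed as potassium salt) | C[C@H](CCCCCC/C=C\c1ccccc1)C[C@@](C)(CC(C)=COC)OO | intermediate (not isolated)
15 | (4S,6R,13Z)-1-methoxy-2,4,6-trimethyl-14-phenyltetradeca-1,13-dien-4-yl ethaneperoxoate | C[C@H](CCCCCC/C=C\c1ccccc1)C[C@@](C)(CC(C)=COC)OOC(C)=O | intermediate
16 | (4S,6R,13Z)-2,4,6-trimethyl-1-oxo-14-phenyltetradec-13-en-4-yl ethaneperoxoate (2RS) | C[C@H](CCCCCC/C=C\c1ccccc1)C[C@@](C)(CC(C)C=O)OOC(C)=O | intermediate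
17 | (6S)-3-hydroxy-3,4,6-trimethyl-6-[(2R,9Z)-2-methyl-10-phenyldec-9-en-1-yl]-1,2-dioxane-4-carbaldehyde (formed as lithium alkoxide) | C[C@H](CCCCCC/C=C\c1ccccc1)C[C@@]1(C)CC(C)(C=O)C(C)(O)OO1 | intermediate (not isolated)
18 | (3S,4R,6S)-3,4,6-trimethyl-6-[(2R,9Z)-2-methyl-10-phenyldec-9-en-1-yl]-1,2-dioxan-3-ol | C[C@H](CCCCCC/C=C\c1ccccc1)C[C@@]1(C)C[C@@H](C)[C@@](C)(O)OO1 | target

**Total steps:** 11. **Longest linear sequence:** 10 (steps 1–3 and 5–11, from 1).

**Steps most likely to fail**

Step 11. The enolate may attack the peroxide oxygen instead of the carbonyl (oxetane closure with loss of acetate) or react intermolecularly, and protonation at C4 may show little selectivity. The fallback sets out from 16. Diazomethane in Et2O at 0 °C converts the aldehyde into the methyl ketone (Büchner–Curtius–Schlotterbeck homologation), giving (5S,7R,14Z)-3,5,7-trimethyl-2-oxo-15-phenylpentadec-14-en-5-yl ethaneperoxoate F1. K2CO3 in MeOH at 0 °C then cleaves the perester, and the freed γ-hydroperoxy ketone closes by hemiketalisation; the fallback comes back at 18. The C4 epimers are equilibrated and separated as in the main route.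

Step 8. Conjugate addition at the fully substituted β-carbon may be slow, and E/Z scrambling through a dienamine may erode enantioface selection at the peroxide-bearing carbon. The fallback sets out from 11 and uses the oxetane route to tertiary hydroperoxides. Sharpless epoxidation with kinetic resolution (Ti(OiPr)4, D-(−)-diisopropyl tartrate, t-BuOOH, 4 Å sieves, CH2Cl2, −20 °C) consumes the (2R) epimer and gives (2R,3R,4R,6R,13Z)-3,4-epoxy-4,6-dimethyl-14-phenyltetradec-13-en-2-ol F2; the unreacted (2S) epimer is recycled through 12. NaAlH2(OCH2CH2OMe)2 opens the epoxide at C3 to (2R,4R,6R,13Z)-4,6-dimethyl-14-phenyltetradec-13-ene-2,4-diol F3. MeSO2Cl/Et3N gives the secondary mesylate (2R,4R,6R,13Z)-4-hydroxy-4,6-dimethyl-14-phenyltetradec-13-en-2-yl methanesulfonate F4, and KOt-Bu closes it to (2R,4S)-2,4-dimethyl-2-[(2R,9Z)-2-methyl-10-phenyldec-9-en-1-yl]oxetane F5. Ethereal H2O2 with Me3SiOSO2CF3 at −78 °C opens the oxetane at the tertiary carbon with inversion to (2S,4S,6R,13Z)-4-hydroperoxy-4,6-dimethyl-14-phenyltetradec-13-en-2-ol F6. Dess–Martin oxidation of the secondary alcohol then gives the hydroperoxy ketone, which closes; the fallback comes back at 13.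

Step 9. The carbonyl may stay masked as the hemiketal alkoxide so that olefination stalls, or the peroxide may be reduced by phosphonium species. The fallback sets out from 13. Et3SiOSO2CF3 and 2,6-lutidine at −78 °C cap the ring-opened hydroperoxide as (4S,6R,13Z)-4,6-dimethyl-14-phenyl-4-[(triethylsilyl)peroxy]tetradec-13-en-2-one F7, a neutral free ketone. Wittig reaction with Ph3P=CHOMe at −78 °C gives triethyl{[(4S,6R,13Z)-1-methoxy-2,4,6-trimethyl-14-phenyltetradeca-1,13-dien-4-yl]peroxy}silane F8. Bu4NF/AcOH removes silicon and Ac2O/pyridine acetylates the hydroperoxide 14 at once; the fallback comes back at 15.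

**Further compounds**

F1 | step 11 | (5S,7R,14Z)-3,5,7-trimethyl-2-oxo-15-phenylpentadec-14-en-5-yl ethaneperoxoate (3RS) | C[C@H](CCCCCC/C=C\c1ccccc1)C[C@@](C)(CC(C)C(C)=O)OOC(C)=O
F2 | step 8 | (2R,3R,4R,6R,13Z)-3,4-epoxy-4,6-dimethyl-14-phenyltetradec-13-en-2-ol | C[C@@H](O)[C@H]1O[C@]1(C)C[C@H](C)CCCCCC/C=C\c1ccccc1
F3 | step 8 | (2R,4R,6R,13Z)-4,6-dimethyl-14-phenyltetradec-13-ene-2,4-diol | C[C@@H](O)C[C@](C)(O)C[C@H](C)CCCCCC/C=C\c1ccccc1
F4 | step 8 | (2R,4R,6R,13Z)-4-hydroxy-4,6-dimethyl-14-phenyltetradec-13-en-2-yl methanesulfonate | C[C@@H](OS(C)(=O)=O)C[C@](C)(O)C[C@H](C)CCCCCC/C=C\c1ccccc1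
F5 | step 8 | (2R,4S)-2,4-dimethyl-2-[(2R,9Z)-2-methyl-10-phenyldec-9-en-1-yl]oxetane | C[C@H]1C[C@@](C)(C[C@H](C)CCCCCC/C=C\c2ccccc2)O1
F6 | step 8 | (2S,4S,6R,13Z)-4-hydroperoxy-4,6-dimethyl-14-phenyltetradec-13-en-2-ol | C[C@H](O)C[C@@](C)(OO)C[C@H](C)CCCCCC/C=C\c1ccccc1
F7 | step 9 | (4S,6R,13Z)-4,6-dimethyl-14-phenyl-4-[(triethylsilyl)peroxy]tetradec-13-en-2-one | C[C@H](CCCCCC/C=C\c1ccccc1)C[C@@](C)(CC(C)=O)OO[Si](CC)(CC)CC
F8 | step 9 | triethyl{[(4S,6R,13Z)-1-methoxy-2,4,6-trimethyl-14-phenyltetradeca-1,13-dien-4-yl]peroxy}silane | C[C@H](CCCCCC/C=C\c1ccccc1)C[C@@](C)(CC(C)=COC)OO[Si](CC)(CC)CC
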